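The cedar run looks nearly like your flask: the same 0.0858 M of Q, but 0.092 M of E where the flask holds 0.066 M. Cedar came to rest with E at 0 % and J plus Z at 48.3 % of the E charged, while 48.2 % of its Q stayed unused. So cedar stopped by losing its E, and what remains to ask of the flask is how E divides.

| setting | cedar | alder | flask |
|---|---|---|---|
| E | 0.092 M | 0.15 M | 0.066 M |
| Q | 0.0858 M | 0.0858 M | 0.0858 M |
| remark | run made earlier | run made earlier |  |
| time |  |  | 10 d |

- cedar (time / d: E / %, J / %, Z / %): 1.25: 0.3, 27.3, 20.5; 2.50: 0, 27.7, 20.6; 3.00: 0.8, 28.2, 21.3; 5.00: 0, 27.6, 20.9; 6.00: 0, 27.5, 21.1; 8.00: 0, 27.5, 20.8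
- alder (time / d: E / %, J / %, Z / %): 0.417: 2.6, 19.6, 14.2; 1.25: 0.5, 21.6, 15.0; 2.50: 0.9, 20.8, 15.6; 3.00: 0, 20.6, 16.3; 5.00: 0, 21.3, 16.3; 6.00: 0.6, 20.1, 16.8; 8.00: 1.1, 21.7, 16.7

(readings scatter by 0.5 percentage points)

- which holds at 10 d: what has brought the reaction to rest, or that it has not come to rest (forward and back rates have come level / Q has run out first / all of E has reacted / it is still moving)
- share of the E used up at 10 d
- J at 10 d, in percent of the E charged
- Z at 10 d, in percent of the E charged
- amount of J if the flask were left three thousand times as long, in percent of the E charged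

- a species is counted by the E in it: one L counts as two
- steps under discussion: E <-> G; E + Q -> Z; Q + G -> J; 2 E -> L
- the reaction counts as stopped when no species that holds the E changes by six tenths of a point or more over the second half of the time

Divide the rate at which E is lost by the rate at which Q is lost, and time drops out. Each Q taken carries one E into J or Z, while r E/Q further E goes to L, where r is a selectivity factor. Put r = 2 and integrate until E is gone: the capture share, the part of the charged E that ends in J plus Z, is the charge of Q over the sum of the charges of Q and E. Cedar gives 48.3 % by this rule, matching its last reading. Alder gives 36.4 %, and its sums of J and Z from 2.50 d on scatter between 36.4 % and 38.4 %, so there the rule sits at the low edge of the readings.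

Your flask starts leaner in E, 0.769 of E per Q against 1.07 in cedar, so L competes less, and its capture share is C = 56.5 %. Split as in cedar's last reading, that makes J 32.2 % and Z 24.3 %, and cedar's flat readings say J then stays.

The forecast says all of E has reacted, with 100 % of E used, J 32.4 %, Z 24.7 % and J 32.4 % after the long wait, a little above my J and Z: “Nothing changes later.”

The flask gives all of E has reacted, with 100 % of E used, J 32.7 %, Z 24.5 %, and J 32.7 % after the long wait.

    E ⇌ G (K = 0.510, k = 2.89 h⁻¹)
    E + Q → Z (k = 1.92 M⁻¹ h⁻¹)
    Q + G → J (k = 5.41 M⁻¹ h⁻¹)
    2 E → L (k = 6.19 M⁻¹ h⁻¹)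

In this flask J plus Z comes to 57.2 % against C of 56.5 %. Take the neighbour with 0.026 M of E: the same rule gives 76.7 %, and that flask ends with J 44.1 % and Z 33.1 %, which sum to 77.2 %. The reverse step, G to E, is the main reason J stays low in your flask: with that step taken away, J stands at 84.1 % instead of 32.7 %.

(The readings are calculated from invented constants; noise was put on by code.)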